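Numbering of the tricyclic core used throughout (cyclobuta[a]indane): C1 = CMe2, C2 = the CH that carries boron or the catechol ring, C2a = benzylic ring-fusion CH, C3–C6 = the four outer carbons of ring A, C7 = CH2, C7a = second ring-fusion carbon. For benzocycloheptenone 7: C5 = CH2, C6 = C=O, C7 = CMe2, C8=C9 = alkene, C9 benzylic.

## Analysis of the target

The target 23 is built on a cyclobuta[a]indane: benzene ring A is fused to cyclopentane ring B, and ring B shares its C2a–C7a bond with cyclobutane ring C. Ring A also carries a methoxy group on C6 and a 2,2-dimethyl-2H-pyran ring D across C3–C4 (oxygen on C4), and C2 bears a 3,4-dihydroxyphenyl group (ring E). All four cyclobutane carbons are substituted: C1 is quaternary, and C2 (S), C2a (R) and C7a (S) are three contiguous stereocentres. The B/C fusion can only be cis, so the elements that must be controlled are the trans relationship between ring E on C2 and ring A on C2a, and the absolute configuration. The sensitive groups are the catechol (oxidation), the chromene double bond (no late hydrogenolysis, no strong acid), the electron-rich ring A, and the cyclobutane, which is benzylic at C2 and C2a and opens readily once a cation or an acceptor group sits next to it. The synthesis is hard because a fully substituted, enantiopure cyclobutane with a quaternary carbon must be made, and because ring D must be placed on the ring-fusion side of ring A (C3) and not between the two oxygens (C5). The strategy rests on one feature: if the C2a–C7a bond is removed, rings B and C merge into one benzo-fused seven-membered ring. Drawn with C7a as a ketone carbon and C2a–C2 as a styrene double bond, this is benzocycloheptenone 7, in which the benzylic alkene carbon C9 and the carbonyl carbon C6 face each other across the ring, so that one transannular bond restores both small rings.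

## Retrosynthetic reasoning

**Ring D.** The O–CMe2 bond and the bond between C3 and the pyran CH are cut. The chromene is the electrocyclisation product of ortho-quinone methide 22, which comes from allylic benzylic alcohol 21 by dehydration, and 21 comes from salicylaldehyde 19 and alkenyl Grignard reagent 20. This is done last because the chromene double bond would not survive hydrogenation or the Lewis acid needed for dealkylation. The forward steps must add four carbons to a hindered aldehyde and close the ring without acid strong enough to harm the cyclobutane.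

**Aldehyde carbon and free phenols.** In 19 the C3–CHO bond and three O–alkyl bonds are cut, leading through aldehyde 18 to tetracycle 16, in which the catechol is a bis-benzyl ether and ring A a dimethyl ether. Benzyl is chosen because a boron Lewis acid can remove it together with the one methyl ether that is chelated by the aldehyde, before any chromene exists. The forward formylation must choose C3 (ortho and para to the two oxygens) over C5 (between them) and ring A over ring E.

**C2–aryl bond.** The bond between C2 and ring E is cut to give secondary boronic ester 12 and aryl bromide 13. The cut is made here because boron on C2 is what the key step delivers, already trans to ring A. The forward coupling (through aryllithium 14 and boronate complex 15) has to transfer the cyclobutyl group from boron to carbon with retention.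

**Hydroxyl on C7a.** The C7a–H bond of 12 is traced back to indene 11 and then to tertiary alcohol 10. The oxygen is removed before the arylation, because a free alkoxide cis to boron would compete for boron and consume 14, and because catalytic hydrogenation is still allowed while no benzyl ether is present. An acid-mediated ionic reduction was considered and set aside. A cation on C7a is a cyclobutyl cation next to the gem-dimethyl carbon and would be expected to contract to a cyclopropylcarbinyl cation. The forward sequence is therefore a syn elimination followed by hydrogenation, and the cis fusion returns by necessity.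

**C2a–C7a bond (key disconnection).** Cutting this bond in 10 and removing boron from C2 gives benzocycloheptenone 7 and diboron reagent 8. No other cut removes two rings and three stereocentres at once while leaving an achiral, easily made precursor. The forward reaction (through boryl ether 9) must put boron on C8 and copper on C9 of the cis alkene from one face, then join C9 to the carbonyl carbon C6 across the ring.

**Seven-membered ring.** The C8=C9 double bond of 7 is cut by ring-closing metathesis to diene 6. The styrene of 6 comes from aldehyde 5, which is unmasked from acetal 4. The aryl–CH2 bond of 4 is cut to aryl bromide 2 and ketone 3, which can enolise on one side only. Acetal 2 comes from aldehyde 1. The precursor is thus reached in five standard steps and the risk of the route is concentrated in the key step.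

## Alternatives that were turned down

**Alternative 1:** Ring A is disconnected at the arene bond between the ester-bearing carbon and the carbon attached to the cyclobutane. In the forward step the dioxinone of diketo-dioxinone A1 would be opened by heating in an alcohol to a triketo ester. A carbonate base would then add the ester α-carbon to the cyclopentanone carbonyl and dehydrate to resorcylate A2.
- For: the oxygen pattern of ring A arises without ambiguity. A2 has the ester on the future chromene carbon, a hydrogen-bonded phenol next to it and a free phenol that can be methylated selectively. On this point it is stronger than the chosen route, which must rely on the regioselectivity of a formylation.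
- Against: the whole stereochemical problem is moved into the bicyclic ketone of A1, for which the disconnection offers no solution. A1 is also a donor–acceptor cyclobutane (electron-rich aryl next to a ketone-bearing carbon) whose ring bond can ionise during acylation and aldol folding. The triketo ester can close to a pyrone instead.
- Comparison: the chosen strategy sets all three stereocentres in one catalytic step and never places an acceptor on the cyclobutane.

**Alternative 2:** The cyclobutane is cut into two alkenes, cinnamate A3 and styrene A4. Under visible light with a chiral oxazaborolidine Lewis acid and a triplet sensitiser they would give cyclobutane A5.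
- For: it is the most direct way to the four-membered ring. Both aryl groups and the quaternary carbon are set in one convergent, catalytic, enantioselective step, no sp3–sp2 coupling is needed, and the later Friedel–Crafts closure onto the symmetric dimethoxyphenyl ring has no regiochemical question. On convergence and step count to the cyclobutane it is stronger.
- Against: A5 is all-trans, so the ester is trans to the arene with which it must form ring B, and that ring can only be cis-fused. A contra-thermodynamic epimerisation α to the ester would be needed. The crossed cycloaddition of a cinnamate with a trisubstituted styrene also competes with dimerisation and E/Z isomerisation. The ester carbon must then be acylated onto ring A and deoxygenated, and the chromene problem remains as in the chosen route.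
- Comparison: the chosen strategy obtains the cis fusion by construction and makes ring B in the same step as ring C.

**Alternative 3:** Both bonds from ring A to ring B are cut. A Catellani reaction would join iodochromene A6 and cyclobutenylmethyl bromide A7 by ortho C–H alkylation, ipso arylpalladation of the cyclobutene and hydride capture, giving A8.
- For: it is the most convergent plan. The chromene is in place from the start, so no late formylation is needed, and only debenzylation follows. On late-stage economy it is stronger.
- Against: the ring closure is a 5-endo arylpalladation of the ring-fusion alkene. A syn addition would put palladium on the ring-fusion carbon on the same face as the arene and push the CH2 tether to the opposite face, which is a trans-fused four/five system that cannot form. The competing 4-exo mode would give a benzocyclobutene, and the chromene double bond is a second Heck acceptor. Removing the benzyl groups from A8 must spare the chromene alkene, and A7 needs an asymmetric synthesis of its own.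
- Comparison: the chosen strategy forms the same ring by addition to a carbonyl group, where the cis fusion is the only possible outcome, and creates the chirality catalytically from an achiral precursor.

Key step: step 6

Assumption: the sense of induction of a given Ph-BPE antipode on the new substrate 7 cannot be predicted with certainty; the route is written with (R,R)-Ph-BPE, and (S,S)-Ph-BPE takes its place without other change if the first run shows the mirror-image sense.

## Route

Step 1
Reactants: 1 2-bromo-3,5-dimethoxybenzaldehyde
Product: 2 2-(2-bromo-3,5-dimethoxyphenyl)-1,3-dioxolane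
Conditions: HOCH2CH2OH, TsOH·H2O (cat.), PhMe, reflux, Dean–Stark
Reagents that add atoms: ethylene glycol, OCCO
Why: Acid-catalysed acetalisation with azeotropic removal of water masks the aldehyde, which would otherwise condense with the ketone enolate in step 2.

Step 2
Reactants: 2 2-(2-bromo-3,5-dimethoxyphenyl)-1,3-dioxolane; 3 3,3-dimethylpent-4-en-2-one
Product: 4 1-[2-(1,3-dioxolan-2-yl)-4,6-dimethoxyphenyl]-3,3-dimethylpent-4-en-2-one
Conditions: Pd(OAc)2 (3 mol%), XPhos (6 mol%), NaOtBu (2.5 equiv.), THF, 70 °C
Reagents that add atoms: none
Why: Pd-catalysed α-arylation of a ketone enolate (oxidative addition to zerovalent palladium, enolate binding, C–C reductive elimination); 3 can enolise only at its methyl group, the di-ortho-substituted aryl group prevents a second arylation, and enolate coupling should outrun Heck insertion into the hindered vinyl group.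

Step 3
Reactants: 4 1-[2-(1,3-dioxolan-2-yl)-4,6-dimethoxyphenyl]-3,3-dimethylpent-4-en-2-one
Product: 5 2-(3,3-dimethyl-2-oxopent-4-en-1-yl)-3,5-dimethoxybenzaldehyde
Conditions: 2 M HCl, THF, rt; NaHCO3
Reagents that add atoms: water, O
Why: Acid hydrolysis of the dioxolane; the quaternary α-carbon excludes an intramolecular aldol condensation, and any cyclic hemiacetal or benzopyrylium form should revert to 5 on neutral work-up.

Step 4
Reactants: 5 2-(3,3-dimethyl-2-oxopent-4-en-1-yl)-3,5-dimethoxybenzaldehyde
Product: 6 1-(2-ethenyl-4,6-dimethoxyphenyl)-3,3-dimethylpent-4-en-2-one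
Conditions: Ph3PCH3Br, KN(SiMe3)2, THF, −78 → 0 °C
Reagents that add atoms: methyltriphenylphosphonium bromide, C[P+](c1ccccc1)(c1ccccc1)c1ccccc1.[Br-]
Why: Wittig methylenation; the ylide should add to the aromatic aldehyde far faster than to the ketone flanked by CMe2, and addition at −78 °C is expected to outpace deprotonation of the benzylic ketone CH2.

Step 5
Reactants: 6 1-(2-ethenyl-4,6-dimethoxyphenyl)-3,3-dimethylpent-4-en-2-one
Product: 7 2,4-dimethoxy-7,7-dimethyl-5,7-dihydro-6H-benzo[7]annulen-6-one (cis C8=C9 ring alkene)
Conditions: second-generation Grubbs catalyst (H2IMes)(PCy3)Cl2Ru=CHPh (5 mol%), CH2Cl2 (5 mM), 40 °C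
Reagents that add atoms: none
Why: Ring-closing metathesis of a styrene with a vinyl group gives the seven-membered ring with a necessarily cis alkene; the gem-dimethyl group favours the folded conformer (Thorpe–Ingold effect) and loss of ethylene drives the reaction.

Step 6
Reactants: 7 2,4-dimethoxy-7,7-dimethyl-5,7-dihydro-6H-benzo[7]annulen-6-one; 8 bis(pinacolato)diboron
Product: 10 (2S,2aR,7aR)-4,6-dimethoxy-1,1-dimethyl-2-(4,4,5,5-tetramethyl-1,3,2-dioxaborolan-2-yl)-1,2,2a,7-tetrahydro-7aH-cyclobuta[a]inden-7a-ol (cis ring fusion, boron trans to ring A), via O-boryl ether 9 (not isolated)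
Conditions: CuCl (10 mol%), (R,R)-Ph-BPE (11 mol%), NaOtBu (20 mol%), THF, 0 °C → rt; aq. NH4Cl
Reagents that add atoms: none
Why: Proposed new method: the ligated copper tert-butoxide and 8 give a monovalent copper boryl, L*Cu–Bpin, which adds syn across the C8=C9 bond of 7 with boron on C8 and copper on benzylic C9; the benzylcopper then adds across the ring to the C6 carbonyl with retention at carbon, and the copper alkoxide is borylated by 8 to give 9 and regenerate the catalyst. The closest known reaction type is the CuCl/bisphosphine-catalysed enantioselective borylcupration of styrenes whose benzylcopper is trapped by a tethered ketone or alkyl sulfonate (the latter also giving cyclobutylboronates); new here is that nucleophile and electrophile sit in the same seven-membered ring. The one new C9–C6 bond closes the cyclobutane in a 4-exo-trig mode along the C8–C7 tether and the five-membered ring in a 5-exo-trig mode along the arene–CH2 tether. C2 and C2a are set in the borylcupration, whose face is chosen by the ligand; because the ring alkene is cis, syn addition followed by retentive C–C bond formation places boron trans to ring A. C7a is not free, since the carbonyl carbon can only be reached on the face that gives the cis-fused bicycle. The step needs benzylic regioselectivity of cupration (secured by the aryl group, whose methoxy groups are meta to the alkene-bearing carbon and do not deactivate it), alkene over carbonyl chemoselectivity (the ketone is shielded by CMe2 from intermolecular boryl addition) and ring closure ahead of protonation (no proton source is added and the base is catalytic). The gem-dimethyl group and the ring hold C9 and C6 close, and O–B bond formation is counted on to trap the strained copper cyclobutanolate before β-carbon elimination reverses the closure.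

Step 7
Reactants: 10 (2S,2aR,7aR)-4,6-dimethoxy-1,1-dimethyl-2-(4,4,5,5-tetramethyl-1,3,2-dioxaborolan-2-yl)-1,2,2a,7-tetrahydro-7aH-cyclobuta[a]inden-7a-ol
Product: 11 (2S,2aS)-4,6-dimethoxy-1,1-dimethyl-2-(4,4,5,5-tetramethyl-1,3,2-dioxaborolan-2-yl)-2,2a-dihydro-1H-cyclobuta[a]indene (C7=C7a double bond)
Conditions: Burgess reagent (MeO2CN−SO2N+Et3), PhMe, 50 °C
Reagents that add atoms: none
Why: Burgess dehydration; the sulfamate ester should collapse by syn elimination with the benzylic C7–H, so that the C–O bond breaks as the conjugated indene forms and a free cyclobutyl cation, which could contract to a cyclopropylcarbinyl cation, is avoided; elimination towards C2a would give a far more strained ring-fusion cyclobutene.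

Step 8
Reactants: 11 (2S,2aS)-4,6-dimethoxy-1,1-dimethyl-2-(4,4,5,5-tetramethyl-1,3,2-dioxaborolan-2-yl)-2,2a-dihydro-1H-cyclobuta[a]indene
Product: 12 (2S,2aS,7aS)-4,6-dimethoxy-1,1-dimethyl-2-(4,4,5,5-tetramethyl-1,3,2-dioxaborolan-2-yl)-2,2a,7,7a-tetrahydro-1H-cyclobuta[a]indene (cis ring fusion, boron trans to ring A)
Conditions: H2 (1 atm), Pd/C, EtOAc, rt
Reagents that add atoms: none
Why: Heterogeneous hydrogenation of the strained styrenic alkene; hydrogen can add to C7a only on the face of the C2a–H, because the cyclobutane cannot span a trans fusion, so C7a is reset with cis fusion; no benzyl ether is present yet and the alkyl boronate is inert.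

Step 9
Reactants: 12 (2S,2aS,7aS)-4,6-dimethoxy-1,1-dimethyl-2-(4,4,5,5-tetramethyl-1,3,2-dioxaborolan-2-yl)-2,2a,7,7a-tetrahydro-1H-cyclobuta[a]indene; 13 4-bromo-1,2-bis(benzyloxy)benzene
Product: 16 (2S,2aR,7aS)-2-[3,4-bis(benzyloxy)phenyl]-4,6-dimethoxy-1,1-dimethyl-2,2a,7,7a-tetrahydro-1H-cyclobuta[a]indene (aryl trans to ring A), via aryllithium 14 (not isolated), via lithium boronate complex 15 (not isolated)
Conditions: 13, n-BuLi, THF, −78 °C; 12, −78 °C; NBS, THF–MeOH, −78 °C → rt
Reagents that add atoms: none
Why: Stereoretentive sp2–sp3 coupling of a boronic ester with an electron-rich aryllithium by 1,2-metallate rearrangement; NBS should brominate the aryl ring of 15 ortho to boron and para to the 3-benzyloxy group, which triggers migration of the cyclobutyl group from boron to carbon with retention, and loss of bromide and boron restores the arene; C2 keeps its configuration, so ring E stands trans to ring A.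

Step 10
Reactants: 16 (2S,2aR,7aS)-2-[3,4-bis(benzyloxy)phenyl]-4,6-dimethoxy-1,1-dimethyl-2,2a,7,7a-tetrahydro-1H-cyclobuta[a]indene
Product: 18 (2S,2aR,7aS)-2-[3,4-bis(benzyloxy)phenyl]-4,6-dimethoxy-1,1-dimethyl-2,2a,7,7a-tetrahydro-1H-cyclobuta[a]indene-3-carbaldehyde, via iminium chloride 17 (not isolated)
Conditions: POCl3, DMF, 0 → 50 °C; aq. NaOAc
Reagents that add atoms: N,N-dimethylformamide, CN(C)C=O; water, O
Why: Vilsmeier–Haack formylation; C3 is ortho to the C4 methoxy and para to the C6 methoxy group, whereas C5 lies between two methoxy groups, one of which is turned towards C5 by the C7 methylene, and the catechol diether ring E is much less nucleophilic than the resorcinol diether ring A.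

Step 11
Reactants: 18 (2S,2aR,7aS)-2-[3,4-bis(benzyloxy)phenyl]-4,6-dimethoxy-1,1-dimethyl-2,2a,7,7a-tetrahydro-1H-cyclobuta[a]indene-3-carbaldehyde
Product: 19 (2S,2aR,7aS)-2-(3,4-dihydroxyphenyl)-4-hydroxy-6-methoxy-1,1-dimethyl-2,2a,7,7a-tetrahydro-1H-cyclobuta[a]indene-3-carbaldehyde
Conditions: BCl3, C6HMe5, CH2Cl2, −78 → 0 °C; MeOH
Reagents that add atoms: none
Why: BCl3 cleaves aryl benzyl ethers at low temperature (pentamethylbenzene traps the benzyl cations) and, through chelation with the aldehyde, the ortho methyl ether on C4; the C6 methyl ether has no chelating neighbour and should survive.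

Step 12
Reactants: 19 (2S,2aR,7aS)-2-(3,4-dihydroxyphenyl)-4-hydroxy-6-methoxy-1,1-dimethyl-2,2a,7,7a-tetrahydro-1H-cyclobuta[a]indene-3-carbaldehyde; 20 2-methylprop-1-enylmagnesium bromide
Product: 21 4-[(2S,2aR,7aS)-4-hydroxy-3-(1-hydroxy-3-methylbut-2-en-1-yl)-6-methoxy-1,1-dimethyl-2,2a,7,7a-tetrahydro-1H-cyclobuta[a]inden-2-yl]benzene-1,2-diol (both epimers at the carbinol carbon)
Conditions: 20 (6 equiv.), THF, 0 °C → rt; aq. NH4Cl
Reagents that add atoms: none
Why: Grignard addition to a salicylaldehyde; three equivalents are consumed by the phenols and the magnesium phenoxide next to the aldehyde still accepts the alkenyl nucleophile; the new carbinol centre forms as both epimers, which does not matter because it is lost in step 13.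

Step 13
Reactants: 21 4-[(2S,2aR,7aS)-4-hydroxy-3-(1-hydroxy-3-methylbut-2-en-1-yl)-6-methoxy-1,1-dimethyl-2,2a,7,7a-tetrahydro-1H-cyclobuta[a]inden-2-yl]benzene-1,2-diol
Product: 23 CNP0207533.1, the 2,2-dimethyl-2H-chromene in which the pyran ring spans C3 (CH=CH) and C4 (oxygen) of the (2S,2aR,7aS)-2-(3,4-dihydroxyphenyl)-6-methoxy-1,1-dimethylcyclobuta[a]indane core, via ortho-quinone methide 22 (not isolated)
Conditions: PPTS (cat.), MgSO4, PhMe, 60 °C
Reagents that add atoms: none
Why: Dehydration of the ortho-hydroxybenzyl allylic alcohol gives vinyl ortho-quinone methide 22, which closes by oxa-6π electrocyclisation to the chromene; the closure is intramolecular and restores aromaticity, so it should outrun addition of the catechol hydroxyls.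

## Compound list

1 | 2-bromo-3,5-dimethoxybenzaldehyde | COc1cc(OC)c(Br)c(C=O)c1 | starting material
2 | 2-(2-bromo-3,5-dimethoxyphenyl)-1,3-dioxolane | COc1cc(OC)c(Br)c(C2OCCO2)c1 | intermediate
3 | 3,3-dimethylpent-4-en-2-one | CC(=O)C(C)(C)C=C | starting material
4 | 1-[2-(1,3-dioxolan-2-yl)-4,6-dimethoxyphenyl]-3,3-dimethylpent-4-en-2-one | C=CC(C)(C)C(=O)Cc1c(OC)cc(OC)cc1C1OCCO1 | intermediate
5 | 2-(3,3-dimethyl-2-oxopent-4-en-1-yl)-3,5-dimethoxybenzaldehyde | C=CC(C)(C)C(=O)Cc1c(OC)cc(OC)cc1C=O | intermediate
6 | 1-(2-ethenyl-4,6-dimethoxyphenyl)-3,3-dimethylpent-4-en-2-one | C=CC(C)(C)C(=O)Cc1c(OC)cc(OC)cc1C=C | intermediate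
7 | 2,4-dimethoxy-7,7-dimethyl-5,7-dihydro-6H-benzo[7]annulen-6-one | COc1cc(OC)c2c(c1)C=CC(C)(C)C(=O)C2 | intermediate
8 | bis(pinacolato)diboron | CC1(C)OB(OC1(C)C)B1OC(C)(C)C(C)(C)O1 | starting material
9 | 2,2'-[(2S,2aR,7aR)-4,6-dimethoxy-1,1-dimethyl-1,2,2a,7-tetrahydro-7aH-cyclobuta[a]indene-2,7a-diyl] C-boronate O-borate bis(pinacol) ester (Bpin on C2, OBpin on C7a) | COc1cc(OC)cc2c1C[C@@]1(OB3OC(C)(C)C(C)(C)O3)[C@@H]2[C@H](B2OC(C)(C)C(C)(C)O2)C1(C)C | intermediate
10 | (2S,2aR,7aR)-4,6-dimethoxy-1,1-dimethyl-2-(4,4,5,5-tetramethyl-1,3,2-dioxaborolan-2-yl)-1,2,2a,7-tetrahydro-7aH-cyclobuta[a]inden-7a-ol | COc1cc(OC)cc2c1C[C@@]1(O)[C@@H]2[C@H](B3OC(C)(C)C(C)(C)O3)C1(C)C | intermediate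
11 | (2S,2aS)-4,6-dimethoxy-1,1-dimethyl-2-(4,4,5,5-tetramethyl-1,3,2-dioxaborolan-2-yl)-2,2a-dihydro-1H-cyclobuta[a]indene | COc1cc(OC)cc2c1C=C1[C@@H]2[C@H](B3OC(C)(C)C(C)(C)O3)C1(C)C | intermediate
12 | (2S,2aS,7aS)-4,6-dimethoxy-1,1-dimethyl-2-(4,4,5,5-tetramethyl-1,3,2-dioxaborolan-2-yl)-2,2a,7,7a-tetrahydro-1H-cyclobuta[a]indene | COc1cc(OC)cc2c1C[C@H]1[C@@H]2[C@H](B3OC(C)(C)C(C)(C)O3)C1(C)C | intermediate
13 | 4-bromo-1,2-bis(benzyloxy)benzene | Brc1ccc(OCc2ccccc2)c(OCc2ccccc2)c1 | starting material
14 | [3,4-bis(benzyloxy)phenyl]lithium | [Li]c1ccc(OCc2ccccc2)c(OCc2ccccc2)c1 | intermediate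
15 | lithium [3,4-bis(benzyloxy)phenyl][(2S,2aS,7aS)-4,6-dimethoxy-1,1-dimethyl-2,2a,7,7a-tetrahydro-1H-cyclobuta[a]inden-2-yl](pinacolato)borate | [Li+].COc1cc(OC)cc2c1C[C@H]1[C@@H]2[C@H]([B-]3(c4ccc(OCc5ccccc5)c(OCc5ccccc5)c4)OC(C)(C)C(C)(C)O3)C1(C)C | intermediate
16 | (2S,2aR,7aS)-2-[3,4-bis(benzyloxy)phenyl]-4,6-dimethoxy-1,1-dimethyl-2,2a,7,7a-tetrahydro-1H-cyclobuta[a]indene | COc1cc(OC)cc2c1C[C@H]1[C@@H]2[C@H](c2ccc(OCc3ccccc3)c(OCc3ccccc3)c2)C1(C)C | intermediate
17 | N-{[(2S,2aR,7aS)-2-[3,4-bis(benzyloxy)phenyl]-4,6-dimethoxy-1,1-dimethyl-2,2a,7,7a-tetrahydro-1H-cyclobuta[a]inden-3-yl]methylidene}-N-methylmethanaminium chloride | COc1cc(OC)c(C=[N+](C)C)c2c1C[C@H]1[C@@H]2[C@H](c2ccc(OCc3ccccc3)c(OCc3ccccc3)c2)C1(C)C.[Cl-] | intermediate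
18 | (2S,2aR,7aS)-2-[3,4-bis(benzyloxy)phenyl]-4,6-dimethoxy-1,1-dimethyl-2,2a,7,7a-tetrahydro-1H-cyclobuta[a]indene-3-carbaldehyde | COc1cc(OC)c(C=O)c2c1C[C@H]1[C@@H]2[C@H](c2ccc(OCc3ccccc3)c(OCc3ccccc3)c2)C1(C)C | intermediate
19 | (2S,2aR,7aS)-2-(3,4-dihydroxyphenyl)-4-hydroxy-6-methoxy-1,1-dimethyl-2,2a,7,7a-tetrahydro-1H-cyclobuta[a]indene-3-carbaldehyde | COc1cc(O)c(C=O)c2c1C[C@H]1[C@@H]2[C@H](c2ccc(O)c(O)c2)C1(C)C | intermediate
20 | 2-methylprop-1-enylmagnesium bromide | CC(C)=C[Mg]Br | starting material
21 | 4-[(2S,2aR,7aS)-4-hydroxy-3-(1-hydroxy-3-methylbut-2-en-1-yl)-6-methoxy-1,1-dimethyl-2,2a,7,7a-tetrahydro-1H-cyclobuta[a]inden-2-yl]benzene-1,2-diol, both carbinol epimers | COc1cc(O)c(C(O)C=C(C)C)c2c1C[C@H]1[C@@H]2[C@H](c2ccc(O)c(O)c2)C1(C)C | intermediate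
22 | (2S,2aR,7aS)-2-(3,4-dihydroxyphenyl)-6-methoxy-1,1-dimethyl-3-(3-methylbut-2-en-1-ylidene)-1,2,2a,3,7,7a-hexahydro-4H-cyclobuta[a]inden-4-one | COC1=CC(=O)C(=CC=C(C)C)C2=C1C[C@H]1[C@@H]2[C@H](c2ccc(O)c(O)c2)C1(C)C | intermediate
23 | CNP0207533.1: 2,2-dimethyl-2H-chromene fused across C3–C4 of the (2S,2aR,7aS)-2-(3,4-dihydroxyphenyl)-6-methoxy-1,1-dimethylcyclobuta[a]indane core | COc1cc2c(c3c1C[C@H]1[C@@H]3[C@H](c3ccc(O)c(O)c3)C1(C)C)C=CC(C)(C)O2 | target

## Step count and least certain steps

Total step count: 13. Longest linear sequence: 13 steps (1 → 23).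

**Step 6 (key step, the proposed new method).** Three processes are most likely to defeat it:
- protonation of the benzylcopper, for example by the acidic C5–H of another molecule of 7, before it reaches the carbonyl, which ends in plain hydroboration;
- reversal of the closure by β-carbon elimination of the strained copper cyclobutanolate;
- slow or poorly face-selective borylcupration at an alkene carbon next to a quaternary centre.

The fallback uses known reaction types, sets out from 1 and 13 and comes back at 16. Suzuki–Miyaura coupling of 1 with 3-methylbut-2-enylboronic acid pinacol ester under conditions selective for the linear isomer (Pd(OAc)2, a biarylphosphine, K3PO4) should give 3,5-dimethoxy-2-(3-methylbut-2-en-1-yl)benzaldehyde F1. Wittig methylenation should give 1-ethenyl-3,5-dimethoxy-2-(3-methylbut-2-en-1-yl)benzene F2. A Heck reaction with 13 (Pd(OAc)2, P(o-tol)3, Et3N) should give 1,2-bis(benzyloxy)-4-{(E)-2-[3,5-dimethoxy-2-(3-methylbut-2-en-1-yl)phenyl]ethenyl}benzene F3. Visible light with a triplet sensitiser such as Ir(ppy)3 should then bring about the intramolecular [2+2] photocycloaddition. The triplet stilbene should close the five-membered ring first, and the resulting 1,4-diradical (benzylic at one end, tertiary at the other) should close the cyclobutane with the aryl group on the less hindered exo face. The product is the racemate, that is 16 together with its mirror image (2R,2aS,7aR)-2-[3,4-bis(benzyloxy)phenyl]-4,6-dimethoxy-1,1-dimethyl-2,2a,7,7a-tetrahydro-1H-cyclobuta[a]indene F4, from which 16 is separated by preparative chromatography on a chiral stationary phase. This path gives up catalytic control of absolute configuration and half of the material, but it also bypasses steps 7 to 9.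

**Step 7.** The tertiary sulfamate may ionise before the C7–H is removed, and the cyclobutyl cation would then rearrange (ring contraction towards the gem-dimethyl carbon). The strain of the ring-fusion alkene may also slow the elimination. The fallback sets out from 10 and comes back at 12 without passing through 11. Acylation with methyl chlorooxoacetate (Et3N, DMAP) should give methyl (2S,2aR,7aR)-4,6-dimethoxy-1,1-dimethyl-2-(4,4,5,5-tetramethyl-1,3,2-dioxaborolan-2-yl)-1,2,2a,7-tetrahydro-7aH-cyclobuta[a]inden-7a-yl oxalate F5. Radical deoxygenation (Bu3SnH, AIBN, PhMe, 110 °C, a Barton–McCombie-type reduction of a tertiary alkyl oxalate) should give 12, since the C7a radical can take up hydrogen only on the face that gives cis fusion.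

**Step 9.** Bromination may occur at the wrong site, either ipso to boron (loss of the aryl group) or on ring A. Migration of the hindered cyclobutyl group, which sits between a quaternary carbon and a ring-fusion carbon, may also be slow. The fallback sets out from 12 and comes back at 16. KHF2 in aqueous MeOH should give potassium trifluoro[(2S,2aS,7aS)-4,6-dimethoxy-1,1-dimethyl-2,2a,7,7a-tetrahydro-1H-cyclobuta[a]inden-2-yl]borate F6. Nickel/photoredox cross-coupling with 13 (NiCl2·glyme, 4,4'-di-tert-butyl-2,2'-bipyridine, [Ir(dF(CF3)ppy)2(bpy)]PF6, Cs2CO3, dioxane, blue light) proceeds through the C2 radical. It is stereoconvergent and should deliver the aryl group on the convex face, trans to ring A, under substrate control.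

**Step 10.** Formylation may be slow because C3 is flanked by the ring-fusion carbon, and attack at C5 or on ring E may compete. The fallback sets out from 16 and comes back at 18. The smaller electrophile NBS (MeCN, 0 °C) should give (2S,2aR,7aS)-2-[3,4-bis(benzyloxy)phenyl]-3-bromo-4,6-dimethoxy-1,1-dimethyl-2,2a,7,7a-tetrahydro-1H-cyclobuta[a]indene F7. Bromine–lithium exchange (n-BuLi, THF, −78 °C) and quenching with DMF should then give 18.

**Step 4.** The ylide may deprotonate the benzylic ketone CH2 instead of adding to the aldehyde, and the enolate can then close onto the aldehyde as a lactolate, which stops the methylenation. The fallback sets out from 1 and comes back at 6 without 2, 4 and 5. Wittig methylenation of 1 should give 2-bromo-1-ethenyl-3,5-dimethoxybenzene F8, and Pd-catalysed α-arylation of 3 with it (Pd(OAc)2, XPhos, NaOtBu) should give 6 directly. The price is possible Heck-type oligomerisation of the bromostyrene.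

## Further compounds

F1 | step 6 | 3,5-dimethoxy-2-(3-methylbut-2-en-1-yl)benzaldehyde | COc1cc(OC)c(CC=C(C)C)c(C=O)c1
F2 | step 6 | 1-ethenyl-3,5-dimethoxy-2-(3-methylbut-2-en-1-yl)benzene | COc1cc(OC)c(CC=C(C)C)c(C=C)c1
F3 | step 6 | 1,2-bis(benzyloxy)-4-{(E)-2-[3,5-dimethoxy-2-(3-methylbut-2-en-1-yl)phenyl]ethenyl}benzene | COc1cc(OC)c(CC=C(C)C)c(/C=C/c2ccc(OCc3ccccc3)c(OCc3ccccc3)c2)c1
F4 | step 6 | (2R,2aS,7aR)-2-[3,4-bis(benzyloxy)phenyl]-4,6-dimethoxy-1,1-dimethyl-2,2a,7,7a-tetrahydro-1H-cyclobuta[a]indene | COc1cc(OC)cc2c1C[C@@H]1[C@H]2[C@@H](c2ccc(OCc3ccccc3)c(OCc3ccccc3)c2)C1(C)C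
F5 | step 7 | methyl (2S,2aR,7aR)-4,6-dimethoxy-1,1-dimethyl-2-(4,4,5,5-tetramethyl-1,3,2-dioxaborolan-2-yl)-1,2,2a,7-tetrahydro-7aH-cyclobuta[a]inden-7a-yl oxalate | COc1cc(OC)cc2c1C[C@@]1(OC(=O)C(=O)OC)[C@@H]2[C@H](B3OC(C)(C)C(C)(C)O3)C1(C)C
F6 | step 9 | potassium trifluoro[(2S,2aS,7aS)-4,6-dimethoxy-1,1-dimethyl-2,2a,7,7a-tetrahydro-1H-cyclobuta[a]inden-2-yl]borate | [K+].COc1cc(OC)cc2c1C[C@H]1[C@@H]2[C@H]([B-](F)(F)F)C1(C)C
F7 | step 10 | (2S,2aR,7aS)-2-[3,4-bis(benzyloxy)phenyl]-3-bromo-4,6-dimethoxy-1,1-dimethyl-2,2a,7,7a-tetrahydro-1H-cyclobuta[a]indene | COc1cc(OC)c(Br)c2c1C[C@H]1[C@@H]2[C@H](c2ccc(OCc3ccccc3)c(OCc3ccccc3)c2)C1(C)C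
F8 | step 4 | 2-bromo-1-ethenyl-3,5-dimethoxybenzene | COc1cc(OC)c(Br)c(C=C)c1
A1 | alternative 1 | 6-{2-[7-(3,4-bis(benzyloxy)phenyl)-6,6-dimethyl-2-oxobicyclo[3.2.0]heptan-3-yl]-2-oxoethyl}-2,2-dimethyl-4H-1,3-dioxin-4-one (cis ring fusion, aryl exo, configured as in 23) | O=C(CC3=CC(=O)OC(C)(C)O3)C1C[C@H]4[C@@H](C1=O)[C@H](c1ccc(OCc5ccccc5)c(OCc5ccccc5)c1)C4(C)C
A2 | alternative 1 | methyl (2S,2aR,7aS)-2-[3,4-bis(benzyloxy)phenyl]-4,6-dihydroxy-1,1-dimethyl-2,2a,7,7a-tetrahydro-1H-cyclobuta[a]indene-3-carboxylate | Oc1cc(O)c(C(=O)OC)c2c1C[C@H]1[C@@H]2[C@H](c2ccc(OCc3ccccc3)c(OCc3ccccc3)c2)C1(C)C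
A3 | alternative 2 | methyl (E)-3-(3,5-dimethoxyphenyl)prop-2-enoate | COC(=O)/C=C/c1cc(OC)cc(OC)c1
A4 | alternative 2 | 1,2-bis(benzyloxy)-4-(2-methylprop-1-en-1-yl)benzene | CC(C)=Cc1ccc(OCc2ccccc2)c(OCc2ccccc2)c1
A5 | alternative 2 | methyl 3-[3,4-bis(benzyloxy)phenyl]-2-(3,5-dimethoxyphenyl)-4,4-dimethylcyclobutane-1-carboxylate, all-trans | COC(=O)[C@@H]1[C@@H](c2cc(OC)cc(OC)c2)[C@H](c2ccc(OCc3ccccc3)c(OCc3ccccc3)c2)C1(C)C
A6 | alternative 3 | 5-iodo-7-methoxy-2,2-dimethyl-2H-chromene | COc1cc(I)c2C=CC(C)(C)Oc2c1
A7 | alternative 3 | (3R)-3-[3,4-bis(benzyloxy)phenyl]-1-(bromomethyl)-4,4-dimethylcyclobut-1-ene | BrCC1=C[C@H](c2ccc(OCc3ccccc3)c(OCc3ccccc3)c2)C1(C)C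
A8 | alternative 3 | bis-benzyl ether of 23 | COc1cc2c(c3c1C[C@H]1[C@@H]3[C@H](c3ccc(OCc4ccccc4)c(OCc4ccccc4)c3)C1(C)C)C=CC(C)(C)O2
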